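**Plan**

1. Retrosynthetic cuts, in order: the ester O–ethyl bond; the C8–CH2 bond to the prenyl group (undoes the dearomatisation of ring A); the C4–C4a bond of pyran ring B (key); the O1–C2 ether bond; the C8–CH2 bond to the side chain; the aryl–acyl bond; inside the side chain, the CH–CH2 bond next to the enoate.
2. Forward: phloroglucinol (ring A) is MOM-protected, acylated by lithiation/Weinreb ketone synthesis, iodinated and joined to the side-chain iodide by Negishi coupling; after deprotection the para hydroxyl is propargylated, ring B is closed by C–C bond formation, ring A is dearomatised by C8-prenylation and the ester is saponified.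
3. Enabling feature: in the free acylphloroglucinol the carbon that becomes C4a is the only unsubstituted carbon of ring A, lies between two oxygen-bearing carbons (future C5 and C8a) and para to a third (future C7), and sits 6-endo to the terminal carbon of a 2-methylbut-3-yn-2-yl ether on the oxygen para to the acyl group (future O1).
4. A gold-catalysed cycloisomerisation therefore closes ring B through C4–C4a while the O1–C2 bond, and with it the orientation of the pyran, stays fixed; the same step uses up the only ring carbon that could compete with C8 in the dearomatising prenylation.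
5. Helpers: the alkyne already has the oxidation level of the chromene, so nothing has to be removed after the key step; the MOM groups leave in step 10 and the oxazolidinone in step 3.
6. Stereochemistry: side-chain centre from an Evans alkylation, E-alkene from the bromoenoate, acyl centre from (2R)-2-methylbutanoic acid, quaternary C8 from ligand-controlled palladium allylation.

Key step: step 12

Remark: ethyl (2E)-4-bromo-2-methylbut-2-enoate and (2R)-2-methylbutanoic acid are taken as catalogue compounds, and the dearomatised compounds 26–28 are mobile enol tautomers written in the tautomer of the given structure.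

**Route**

Step 1
Reactants: 1 (4S)-4-benzyl-1,3-oxazolidin-2-one; 2 3-methylbut-2-enoyl chloride
Product: 4 (4S)-4-benzyl-3-(3-methylbut-2-enoyl)-1,3-oxazolidin-2-one, via lithium oxazolidinide 3 (not isolated)
Conditions: n-BuLi, THF, −78 °C; then 2, −78 → 0 °C
Reagents that add atoms: n-butyllithium, `[Li]CCCC` (lithium of 3 only)
Why: N-acylation of the lithiated oxazolidinone with an acid chloride (standard loading of an Evans auxiliary) is fast at low temperature and leaves the conjugated double bond in place.

Step 2
Reactants: 4 (4S)-4-benzyl-3-(3-methylbut-2-enoyl)-1,3-oxazolidin-2-one; 5 ethyl (2E)-4-bromo-2-methylbut-2-enoate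
Product: 7 ethyl (2E,5S)-5-{[(4S)-4-benzyl-2-oxo-1,3-oxazolidin-3-yl]carbonyl}-2,6-dimethylhepta-2,6-dienoate, via sodium dienolate 6 (not isolated)
Conditions: NaN(SiMe3)2, THF, −78 °C; then 5, −78 → −40 °C
Reagents that add atoms: sodium bis(trimethylsilyl)amide, `C[Si](C)(C)N([Na])[Si](C)(C)C` (sodium of 6 only)
Why: the base removes a γ-proton to give the chelated (Z)-dienolate, which reacts at its α-carbon (deconjugative Evans asymmetric alkylation) by SN2 displacement of the allylic bromide on the face opposite the benzyl group, setting the 5S centre and the isopropenyl group while the E geometry of the enoate is carried over unchanged.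

Step 3
Reactants: 7 alkylated imide
Product: 8 ethyl (2E,5S)-5-(hydroxymethyl)-2,6-dimethylhepta-2,6-dienoate
Conditions: NaBH4, THF–H2O, 0 °C → rt
Reagents that add atoms: none
Why: reductive cleavage of the N-acyl oxazolidinone with borohydride in wet THF is selective for the activated imide carbonyl over the conjugated ester, should not epimerise the α-centre and returns the auxiliary.

Step 4
Reactants: 8 side-chain alcohol
Product: 9 ethyl (2E,5S)-5-(iodomethyl)-2,6-dimethylhepta-2,6-dienoate
Conditions: I2, PPh3, imidazole, CH2Cl2, 0 °C → rt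
Reagents that add atoms: iodine, `II`
Why: Appel iodination of the primary alcohol proceeds under neutral conditions, so the β-stereocentre, the ester and both alkenes are untouched.

Step 5
Reactants: 10 benzene-1,3,5-triol (phloroglucinol)
Product: 11 1,3,5-tris(methoxymethoxy)benzene
Conditions: MOMCl, iPr2NEt, DMF, 0 °C → rt
Reagents that add atoms: chloromethyl methyl ether, `COCCl`
Why: threefold O-alkylation with the reactive α-chloro ether (Williamson-type etherification) masks the phenols as MOM acetals, which later direct the lithiation and survive organozinc chemistry.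

Step 6
Reactants: 12 (2R)-2-methylbutanoic acid
Product: 14 (2R)-N-methoxy-N,2-dimethylbutanamide, via acyl imidazole 13 (not isolated)
Conditions: 1,1'-carbonyldiimidazole, CH2Cl2, rt; then MeNHOMe·HCl, rt
Reagents that add atoms: 1,1'-carbonyldiimidazole, `O=C(n1ccnc1)n1ccnc1` (imidazolyl of 13 only); N,O-dimethylhydroxylamine hydrochloride, `CNOC.Cl`
Why: activation of the acid as its acyl imidazole followed by aminolysis (Weinreb amide synthesis) uses no strong base, so the α-stereocentre of the acid should be preserved.

Step 7
Reactants: 11 1,3,5-tris(methoxymethoxy)benzene; 14 (2R)-N-methoxy-N,2-dimethylbutanamide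
Product: 17 (2R)-2-methyl-1-[2,4,6-tris(methoxymethoxy)phenyl]butan-1-one, via aryllithium 15 (not isolated), via lithium hemiaminal alkoxide 16 (not isolated)
Conditions: n-BuLi, THF, 0 °C; then 14, −78 → 0 °C; H2O
Reagents that add atoms: n-butyllithium, `[Li]CCCC` (lithium of 15 and 16 only)
Why: directed ortho-metalation between two MOM ethers gives the aryllithium, and its addition to the Weinreb amide (Weinreb ketone synthesis) stops at the chelated tetrahedral adduct, which prevents over-addition and keeps the α-centre from enolising until the cold aqueous quench.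

Step 8
Reactants: 17 aryl ketone
Product: 18 (2R)-1-[3-iodo-2,4,6-tris(methoxymethoxy)phenyl]-2-methylbutan-1-one
Conditions: N-iodosuccinimide, MeCN, 0 °C → rt, dark
Reagents that add atoms: N-iodosuccinimide, `O=C1CCC(=O)N1I`
Why: electrophilic aromatic iodination takes place at one of the two equivalent ring CH positions, each activated by two flanking alkoxy groups, and one equivalent of reagent should limit the reaction to the monoiodide.

Step 9
Reactants: 9 side-chain iodide; 18 aryl iodide
Product: 20 ethyl (2E,5R)-2,6-dimethyl-5-{[3-[(2R)-2-methylbutanoyl]-2,4,6-tris(methoxymethoxy)phenyl]methyl}hepta-2,6-dienoate, via alkylzinc iodide 19 (not isolated)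
Conditions: Zn dust, LiCl, THF, 40 °C; then 18, Pd2(dba)3 (cat.), SPhos (cat.), THF, 50 °C
Reagents that add atoms: zinc, `[Zn]` (zinc of 19 only)
Why: zinc insertion into the primary iodide gives an organozinc that tolerates the ester and the ketone, and Negishi sp3–sp2 cross-coupling with the di-ortho-substituted aryl iodide forges the aryl–CH2 bond without touching the β-stereocentre, whose descriptor changes from S to R only because the substituent priorities change.

Step 10
Reactants: 20 tris-MOM coupling product
Product: 21 ethyl (2E,5R)-2,6-dimethyl-5-{[2,4,6-trihydroxy-3-[(2R)-2-methylbutanoyl]phenyl]methyl}hepta-2,6-dienoate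
Conditions: ZnBr2, n-PrSH, CH2Cl2, 0 °C
Reagents that add atoms: none
Why: ZnBr2-assisted thiolysis (acetal exchange) cleaves the three phenolic MOM acetals quickly under nearly neutral conditions, avoiding protic acid that could add a phenol across the isopropenyl group or transesterify the ester.

Step 11
Reactants: 21 acylphloroglucinol triol; 22 3-chloro-3-methylbut-1-yne
Product: 23 ethyl (2E,5R)-5-{[2,4-dihydroxy-3-[(2R)-2-methylbutanoyl]-6-[(2-methylbut-3-yn-2-yl)oxy]phenyl]methyl}-2,6-dimethylhepta-2,6-dienoate
Conditions: CuCl2·2H2O (cat.), DBU, MeCN, 0 °C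
Reagents that add atoms: none
Why: copper-catalysed propargylic substitution (through a copper acetylide/allenylidene) etherifies the most acidic hydroxyl, the one para to the acyl group and the only one that cannot hydrogen-bond to the ketone, which places the tertiary propargyl unit on the oxygen that becomes O1 of the pyran.

Step 12
Reactants: 23 aryl propargyl ether
Product: 24 ethyl (2E,5R)-5-{[5,7-dihydroxy-2,2-dimethyl-6-[(2R)-2-methylbutanoyl]-2H-chromen-8-yl]methyl}-2,6-dimethylhepta-2,6-dienoate
Conditions: Ph3PAuNTf2 (2 mol %), CH2Cl2, rt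
Reagents that add atoms: none
Why: Ph3PAuNTf2 (cationic monovalent gold) π-activates the terminal alkyne and the free ring carbon ortho to the ether oxygen (the future C4a) attacks the terminal alkyne carbon anti to gold; the vinylgold arenium ion then loses its ring proton and is protodeaurated, so the C–C bond is the ring-closing bond and the O–C(CH3)2 bond is never broken. The closest known reaction type is the gold-catalysed intramolecular hydroarylation (alkyne cycloisomerisation) of aryl propargyl ethers to 2H-chromenes. Ring B closes in the 6-endo-dig mode, favoured over 5-exo-dig because the internal alkyne carbon is shielded by the adjacent quaternary carbon and its attack would give a strained methylene-dihydrobenzofuran. No stereocentre is formed, and the existing side-chain and acyl centres are remote from the cationic site. The step needs site selectivity for the free CH over ipso attack at the alkylated carbon (which cannot rearomatise and reverts), regiochemical fidelity (deprotonation of the arenium ion should outrun any Claisen-type C–O scission that would let the other phenol oxygen reclose) and chemoselectivity for the alkyne over the isopropenyl and enoate alkenes, which the alkynophilic gold and the strongly nucleophilic phloroglucinol carbon should secure. By occupying the last unsubstituted ring carbon the step also leaves C8 as the only carbon open to the prenylation that follows.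

Step 13
Reactants: 24 chromene; 25 3-methylbut-2-en-1-yl acetate
Product: 26 ethyl (2E,5R)-5-{[(8R)-7-hydroxy-2,2-dimethyl-6-[(2R)-2-methylbutanoyl]-8-(3-methylbut-2-en-1-yl)-5-oxo-5,8-dihydro-2H-chromen-8-yl]methyl}-2,6-dimethylhepta-2,6-dienoate
Conditions: Pd2(dba)3·CHCl3 (cat.), DACH-phenyl ligand [N,N'-(trans-cyclohexane-1,2-diyl)bis(2-(diphenylphosphanyl)benzamide)] (cat.; antipode chosen to deliver 8R), Cs2CO3, toluene, 0 °C → rt
Reagents that add atoms: none
Why: oxidative addition of the allylic acetate to zerovalent palladium gives a π-prenyl complex that is attacked at its unsubstituted terminus by C8 of the phenoxide, the only ring carbon still able to react (Tsuji–Trost allylation used as an asymmetric allylic dearomatisation), so ring A is dearomatised to the enolised triketone and the quaternary centre C8 is set by the chiral pocket of the ligand, not by the remote acyclic side-chain centre; which ligand antipode delivers 8R is to be fixed in a pilot run.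

Step 14
Reactants: 26 dearomatised ethyl ester
Product: 28 (2E,5R)-5-{[(8R)-7-hydroxy-2,2-dimethyl-6-[(2R)-2-methylbutanoyl]-8-(3-methylbut-2-en-1-yl)-5-oxo-5,8-dihydro-2H-chromen-8-yl]methyl}-2,6-dimethylhepta-2,6-dienoic acid, via dilithium salt 27 (not isolated)
Conditions: LiOH·H2O, THF–H2O, rt → 40 °C; then 1 M HCl to pH 3
Reagents that add atoms: lithium hydroxide, `[Li+].[OH-]`
Why: saponification of the ethyl enoate proceeds on the dianion (the enolised triketone is deprotonated first, which should protect the ring and the acyl α-centre from retro-Claisen cleavage and epimerisation), and mild acidification releases the target acid.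

**Compound list**

```
1 | (4S)-4-benzyl-1,3-oxazolidin-2-one | O=C1N[C@@H](Cc2ccccc2)CO1 | starting material
2 | 3-methylbut-2-enoyl chloride | CC(C)=CC(=O)Cl | starting material
3 | lithium (4S)-4-benzyl-2-oxo-1,3-oxazolidin-3-ide | [Li]N1C(=O)OC[C@@H]1Cc1ccccc1 | intermediate
4 | (4S)-4-benzyl-3-(3-methylbut-2-enoyl)-1,3-oxazolidin-2-one | CC(C)=CC(=O)N1C(=O)OC[C@@H]1Cc1ccccc1 | intermediate
5 | ethyl (2E)-4-bromo-2-methylbut-2-enoate | BrC/C=C(\C)C(=O)OCC | starting material
6 | sodium (1Z)-1-[(4S)-4-benzyl-2-oxo-1,3-oxazolidin-3-yl]-3-methylbuta-1,3-dien-1-olate | [O-]/C(=C\C(=C)C)N1C(=O)OC[C@@H]1Cc1ccccc1.[Na+] | intermediate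
7 | ethyl (2E,5S)-5-{[(4S)-4-benzyl-2-oxo-1,3-oxazolidin-3-yl]carbonyl}-2,6-dimethylhepta-2,6-dienoate | C=C(C)[C@H](C/C=C(\C)C(=O)OCC)C(=O)N1C(=O)OC[C@@H]1Cc1ccccc1 | intermediate
8 | ethyl (2E,5S)-5-(hydroxymethyl)-2,6-dimethylhepta-2,6-dienoate | C=C(C)[C@H](C/C=C(\C)C(=O)OCC)CO | intermediate
9 | ethyl (2E,5S)-5-(iodomethyl)-2,6-dimethylhepta-2,6-dienoate | C=C(C)[C@H](C/C=C(\C)C(=O)OCC)CI | intermediate
10 | benzene-1,3,5-triol (phloroglucinol) | Oc1cc(O)cc(O)c1 | starting material
11 | 1,3,5-tris(methoxymethoxy)benzene | COCOc1cc(OCOC)cc(OCOC)c1 | intermediate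
12 | (2R)-2-methylbutanoic acid | CC[C@@H](C)C(=O)O | starting material
13 | (2R)-1-(1H-imidazol-1-yl)-2-methylbutan-1-one | O=C([C@H](C)CC)n1ccnc1 | intermediate
14 | (2R)-N-methoxy-N,2-dimethylbutanamide | CON(C)C(=O)[C@H](C)CC | intermediate
15 | [2,4,6-tris(methoxymethoxy)phenyl]lithium | [Li]c1c(OCOC)cc(OCOC)cc1OCOC | intermediate
16 | lithium (2R)-1-[methoxy(methyl)amino]-2-methyl-1-[2,4,6-tris(methoxymethoxy)phenyl]butan-1-olate (either configuration at C1) | [Li]OC(N(C)OC)([C@H](C)CC)c1c(OCOC)cc(OCOC)cc1OCOC | intermediate
17 | (2R)-2-methyl-1-[2,4,6-tris(methoxymethoxy)phenyl]butan-1-one | O=C([C@H](C)CC)c1c(OCOC)cc(OCOC)cc1OCOC | intermediate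
18 | (2R)-1-[3-iodo-2,4,6-tris(methoxymethoxy)phenyl]-2-methylbutan-1-one | O=C([C@H](C)CC)c1c(OCOC)cc(OCOC)c(I)c1OCOC | intermediate
19 | iodo[(2S,4E)-6-ethoxy-5-methyl-6-oxo-2-(prop-1-en-2-yl)hex-4-en-1-yl]zinc | C=C(C)[C@H](C/C=C(\C)C(=O)OCC)C[Zn]I | intermediate
20 | ethyl (2E,5R)-2,6-dimethyl-5-{[3-[(2R)-2-methylbutanoyl]-2,4,6-tris(methoxymethoxy)phenyl]methyl}hepta-2,6-dienoate | C=C(C)[C@H](C/C=C(\C)C(=O)OCC)Cc1c(OCOC)cc(OCOC)c(C(=O)[C@H](C)CC)c1OCOC | intermediate
21 | ethyl (2E,5R)-2,6-dimethyl-5-{[2,4,6-trihydroxy-3-[(2R)-2-methylbutanoyl]phenyl]methyl}hepta-2,6-dienoate | C=C(C)[C@H](C/C=C(\C)C(=O)OCC)Cc1c(O)cc(O)c(C(=O)[C@H](C)CC)c1O | intermediate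
22 | 3-chloro-3-methylbut-1-yne | C#CC(C)(C)Cl | starting material
23 | ethyl (2E,5R)-5-{[2,4-dihydroxy-3-[(2R)-2-methylbutanoyl]-6-[(2-methylbut-3-yn-2-yl)oxy]phenyl]methyl}-2,6-dimethylhepta-2,6-dienoate | C=C(C)[C@H](C/C=C(\C)C(=O)OCC)Cc1c(OC(C)(C)C#C)cc(O)c(C(=O)[C@H](C)CC)c1O | intermediate
24 | ethyl (2E,5R)-5-{[5,7-dihydroxy-2,2-dimethyl-6-[(2R)-2-methylbutanoyl]-2H-chromen-8-yl]methyl}-2,6-dimethylhepta-2,6-dienoate | C=C(C)[C@H](C/C=C(\C)C(=O)OCC)Cc1c2OC(C)(C)C=Cc2c(O)c(C(=O)[C@H](C)CC)c1O | intermediate
25 | 3-methylbut-2-en-1-yl acetate | CC(C)=CCOC(C)=O | starting material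
26 | ethyl (2E,5R)-5-{[(8R)-7-hydroxy-2,2-dimethyl-6-[(2R)-2-methylbutanoyl]-8-(3-methylbut-2-en-1-yl)-5-oxo-5,8-dihydro-2H-chromen-8-yl]methyl}-2,6-dimethylhepta-2,6-dienoate | C=C(C)[C@H](C/C=C(\C)C(=O)OCC)C[C@]1(CC=C(C)C)C(O)=C(C(=O)[C@H](C)CC)C(=O)C2=C1OC(C)(C)C=C2 | intermediate
27 | dilithium (2E,5R)-5-{[(8R)-2,2-dimethyl-6-[(2R)-2-methylbutanoyl]-8-(3-methylbut-2-en-1-yl)-7-oxido-5-oxo-5,8-dihydro-2H-chromen-8-yl]methyl}-2,6-dimethylhepta-2,6-dienoate | C=C(C)[C@H](C/C=C(\C)C(=O)[O-])C[C@]1(CC=C(C)C)C([O-])=C(C(=O)[C@H](C)CC)C(=O)C2=C1OC(C)(C)C=C2.[Li+].[Li+] | intermediate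
28 | (2E,5R)-5-{[(8R)-7-hydroxy-2,2-dimethyl-6-[(2R)-2-methylbutanoyl]-8-(3-methylbut-2-en-1-yl)-5-oxo-5,8-dihydro-2H-chromen-8-yl]methyl}-2,6-dimethylhepta-2,6-dienoic acid | C=C(C)[C@H](C/C=C(\C)C(=O)O)C[C@]1(CC=C(C)C)C(O)=C(C(=O)[C@H](C)CC)C(=O)C2=C1OC(C)(C)C=C2 | target
```

**Count and risks**

Total step count: 14. Longest linear sequence: 10 steps (steps 1–4, then 9–14).

Step 13. The risk is poor facial selectivity at C8 (a mismatched pairing of ligand and side-chain centre) or O-prenylation in place of C-prenylation. In that case the quaternary centre is made without a chiral catalyst. The fallback sets out from 24, which is C-alkylated with 1-bromo-3-methylbut-2-ene under aqueous KOH at 0 °C (phenolate C-alkylation, the classical entry to gem-dialkylated acylphloroglucinols). This should give 26 together with its C8 epimer ethyl (2E,5R)-5-{[(8S)-7-hydroxy-2,2-dimethyl-6-[(2R)-2-methylbutanoyl]-8-(3-methylbut-2-en-1-yl)-5-oxo-5,8-dihydro-2H-chromen-8-yl]methyl}-2,6-dimethylhepta-2,6-dienoate F1. The two diastereomers are separated by preparative HPLC and the route is rejoined at 26.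

Step 11. The risk is poor site selectivity among the three hydroxyls, or C-propargylation at the free ring carbon. In that case ring B is built by a construction that needs no ether. The fallback sets out from 21, which is condensed with 3-methylbut-2-enal (ethylenediammonium diacetate cat., toluene, 80 °C). Knoevenagel-type condensation at the free ring carbon gives the ortho-quinone methide ethyl (2E,5R)-5-{[2,4-dihydroxy-3-[(2R)-2-methylbutanoyl]-5-(3-methylbut-2-en-1-ylidene)-6-oxocyclohexa-1,3-dien-1-yl]methyl}-2,6-dimethylhepta-2,6-dienoate F2, which is not isolated. It should close by oxa-6π electrocyclisation through the oxygen para to the acyl group, the ortho oxygens being engaged in hydrogen bonding to the ketone. The route is rejoined at 24, so step 12 is bypassed as well. In this variant the ring-closing bond is O1–C2 and the orientation of the pyran is no longer locked, which is why it is only the reserve.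

Step 9. The risk is sluggish oxidative addition at the di-ortho-alkoxy aryl iodide, or protodezincation of the organozinc before it couples. In that case the fallback sets out from 9 and 18, which are joined directly by a nickel-catalysed reductive cross-electrophile coupling (NiBr2(dme), 4,4'-di-tert-butyl-2,2'-bipyridine, Mn powder, N,N-dimethylacetamide, rt). No preformed organometallic is needed; the primary homoallyl radical should be captured by nickel faster than it can rearrange through 3-exo closure and reopening. The route is rejoined at 20, and no compound outside the list is made (F0).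

**Further compounds**

```
F1 | step 13 | ethyl (2E,5R)-5-{[(8S)-7-hydroxy-2,2-dimethyl-6-[(2R)-2-methylbutanoyl]-8-(3-methylbut-2-en-1-yl)-5-oxo-5,8-dihydro-2H-chromen-8-yl]methyl}-2,6-dimethylhepta-2,6-dienoate | C=C(C)[C@H](C/C=C(\C)C(=O)OCC)C[C@@]1(CC=C(C)C)C(O)=C(C(=O)[C@H](C)CC)C(=O)C2=C1OC(C)(C)C=C2
F2 | step 11 | ethyl (2E,5R)-5-{[2,4-dihydroxy-3-[(2R)-2-methylbutanoyl]-5-(3-methylbut-2-en-1-ylidene)-6-oxocyclohexa-1,3-dien-1-yl]methyl}-2,6-dimethylhepta-2,6-dienoate | C=C(C)[C@H](C/C=C(\C)C(=O)OCC)CC1=C(O)C(C(=O)[C@H](C)CC)=C(O)C(=CC=C(C)C)C1=O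
F0 | step 9 | none | none
```
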